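**Plan**
- Retrosynthesis: the pivalate on the 4'-oxygen is cut last. Before it, one disconnection opens the pyran (O1–C2 and C4–C4a) and takes the prenyl group off C8 (C8–CH2).
- Enabling feature: in the chromene, C8 and C4a each lie ortho to a ring oxygen (the C7 hydroxyl, and O1 on C8a), and C6, the other ortho carbon of the C7 oxygen, carries the aroyl group. Both C5 units can therefore be returned to those oxygens as a 1,1-dimethylallyl ether and a 1,1-dimethylpropargyl ether.
- The three O–C bonds (tert-allyl, methyl, propargyl) are then cut in reverse order of hydroxyl reactivity of a 2,4,6-trihydroxybenzophenone. The aryl–carbonyl bond is cut to phloroglucinol and 4-(pivaloyloxy)benzoyl chloride.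
- Forward: acylation of the symmetrical triol; para oxygen propargylated, one ortho oxygen methylated, the hydrogen-bonded ortho oxygen tert-allylated; one staged heating moves the prenyl group to C8 and then closes the pyran, the only ring made; methanolysis frees the phenol.
- Stereochemistry: the target has no stereocentre; the C3=C4 alkene is cis because it forms inside the six-membered ring.

Key step: step 8

Assumption: chromene numbering (O1, C2, C3, C4, C4a, C5–C8, C8a) is used for the ring atoms of the key step. Phloroglucinol is chosen as the arene because its three ring carbons are equivalent, so the acylation raises no regiochemical question. The allylic carbonate 10 is prepared (step 6), not bought.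

Step 1
Reactants: 1 4-hydroxybenzoic acid
Product: 2 4-(pivaloyloxy)benzoic acid
Conditions: PivCl, NaOH, H2O/THF, 0 °C; then HCl to pH 2
Reagents that add atoms: pivaloyl chloride, CC(C)(C)C(=O)Cl
Why: Schotten–Baumann acylation, in which the phenoxide of the dianion is acylated, any mixed anhydride at the carboxylate is hydrolysed by the aqueous base, and the hindered ester survives the work-up.

Step 2
Reactants: 2 4-(pivaloyloxy)benzoic acid
Product: 3 4-(pivaloyloxy)benzoyl chloride
Conditions: (COCl)2, DMF (cat.), CH2Cl2, 0 °C to rt
Reagents that add atoms: oxalyl chloride, O=C(Cl)C(=O)Cl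
Why: Standard acid chloride formation through the DMF-derived chloroiminium species, to which an aryl pivalate is inert.

Step 3
Reactants: 3 4-(pivaloyloxy)benzoyl chloride; 4 phloroglucinol (benzene-1,3,5-triol)
Product: 5 4-(2,4,6-trihydroxybenzoyl)phenyl pivalate
Conditions: AlCl3 (3.5 equiv), PhNO2, rt to 45 °C; then ice, aq. HCl
Reagents that add atoms: none
Why: Friedel–Crafts acylation at one of three equivalent ring carbons, where the aluminium-chelated ortho-hydroxy ketone is deactivated towards a second acylation and the pivalate on the electron-poor aroyl ring should neither migrate (Fries) nor cleave at this temperature.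

Step 4
Reactants: 5 4-(2,4,6-trihydroxybenzoyl)phenyl pivalate; 6 3-chloro-3-methylbut-1-yne
Product: 7 4-[2,6-dihydroxy-4-(2-methylbut-3-yn-2-yloxy)benzoyl]phenyl pivalate
Conditions: DBU (1.1 equiv), CuCl2·2H2O (1 mol %), MeCN, −5 to 0 °C
Reagents that add atoms: none
Why: Copper-catalysed propargylic etherification (a Williamson-type O-alkylation in which copper activates the terminal alkyne so that chloride leaves and the phenoxide adds at the tertiary carbon), selective with one equivalent for the 4-hydroxyl because it is the most acidic, is unhindered and is the only one neither flanked by nor hydrogen-bonded to the aroyl group.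

Step 5
Reactants: 7 4-[2,6-dihydroxy-4-(2-methylbut-3-yn-2-yloxy)benzoyl]phenyl pivalate
Product: 8 4-[2-hydroxy-6-methoxy-4-(2-methylbut-3-yn-2-yloxy)benzoyl]phenyl pivalate
Conditions: MeI (1.1 equiv), K2CO3, acetone, rt to 40 °C
Reagents that add atoms: iodomethane, CI
Why: Williamson etherification of one of two equivalent ortho hydroxyls, after which the remaining hydroxyl is locked in a hydrogen bond to the ketone and should be too poorly nucleophilic to react further under these mild conditions.

Step 6
Reactants: 9 2-methylbut-3-en-2-ol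
Product: 10 tert-butyl 2-methylbut-3-en-2-yl carbonate
Conditions: n-BuLi, THF, −78 to 0 °C; then Boc2O, 0 °C to rt; H2O quench
Reagents that add atoms: di-tert-butyl dicarbonate, CC(C)(C)OC(=O)OC(=O)OC(C)(C)C
Why: Alkoxycarbonylation of the lithium alkoxide of a tertiary allylic alcohol, the usual way to make this allyl donor.

Step 7
Reactants: 8 4-[2-hydroxy-6-methoxy-4-(2-methylbut-3-yn-2-yloxy)benzoyl]phenyl pivalate; 10 tert-butyl 2-methylbut-3-en-2-yl carbonate
Product: 11 4-[2-methoxy-4-(2-methylbut-3-yn-2-yloxy)-6-(2-methylbut-3-en-2-yloxy)benzoyl]phenyl pivalate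
Conditions: Pd(PPh3)4 (5 mol %), THF, 0 °C, stopped at full conversion of 8
Reagents that add atoms: none
Why: Tsuji–Trost-type decarboxylative O-allylation, in which zerovalent palladium ionises 10 to a 1,1-dimethylallyl π-complex with loss of CO2, the tert-butoxide set free deprotonates the hydrogen-bonded phenol, and kinetic attack of the phenoxide at the more substituted allyl terminus should give the tertiary ether as long as the mixture is kept cold and not left to re-ionise towards the linear prenyl ether.

Step 8
Reactants: 11 4-[2-methoxy-4-(2-methylbut-3-yn-2-yloxy)-6-(2-methylbut-3-en-2-yloxy)benzoyl]phenyl pivalate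
Product: 15 vismiaphenone F 4'-O-pivalate, via C8-prenylphenol propargyl ether 12 (not isolated), via ortho-allenylphenol 13 (not isolated), via ortho-quinone methide 14 (not isolated)
Conditions: PhNEt2 (degassed), Ar, 100–110 °C until 11 is consumed; then 185 °C, one pot
Reagents that add atoms: none
Why: Gentle heating first drives the aromatic Claisen rearrangement of the 1,1-dimethylallyl ether, a concerted [3,3] shift through a six-membered transition state that forms the C8–CH2 bond with allylic inversion, so the tertiary ether arrives as the linear prenyl group and enolisation gives the C7 phenol 12, hydrogen-bonded to the ketone. At the higher temperature the 1,1-dimethylpropargyl ether on O1 undergoes the propargyl Claisen shift to C4a (the C4a–C4 bond) and enolises to the ortho-allenylphenol 13, whose 1,5-hydrogen shift from the phenol to the central allene carbon gives the (Z)-ortho-quinone methide 14. The pyran ring is closed by thermal disrotatory oxa-6π electrocyclisation of 14, which forms the O1–C2 bond and restores the aromatic ring. Both halves are the established thermal chemistry of aryl 1,1-dimethylallyl ethers (to ortho-prenylphenols) and of aryl 1,1-dimethylpropargyl ethers (to 2,2-dimethyl-2H-chromenes); no stereocentre is created and the C3=C4 alkene is cis because it lies in the ring. The step needs site and order selectivity: the allyl group can only reach C8 because C6 carries the aroyl group, and once C8 is filled C4a is the only ortho carbon left for the propargyl group, which would otherwise be expected to compete for C8. The order should be secured by the lower barrier of the tertiary allyl ether shift and by holding the lower temperature until 11 is gone, while the weakly basic solvent suppresses acid-mediated cyclisation of the prenylphenol and loss of the tertiary allyl group.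

Step 9
Reactants: 15 vismiaphenone F 4'-O-pivalate
Product: 16 vismiaphenone F
Conditions: K2CO3 (0.5 equiv), MeOH, rt; then aq. NH4Cl
Reagents that add atoms: none
Why: Base-mediated transesterification in which methoxide attacks the aryl ester activated by the para ketone and expels the phenoxide, while the chromene, the prenyl group, the methyl ether and the hydrogen-bonded C7 phenol are inert to carbonate in methanol.

**Compound list**

1 | 4-hydroxybenzoic acid | O=C(O)c1ccc(O)cc1 | starting material
2 | 4-(pivaloyloxy)benzoic acid | CC(C)(C)C(=O)Oc1ccc(cc1)C(=O)O | intermediate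
3 | 4-(pivaloyloxy)benzoyl chloride | CC(C)(C)C(=O)Oc1ccc(cc1)C(=O)Cl | intermediate
4 | phloroglucinol (benzene-1,3,5-triol) | Oc1cc(O)cc(O)c1 | starting material
5 | 4-(2,4,6-trihydroxybenzoyl)phenyl pivalate | CC(C)(C)C(=O)Oc1ccc(cc1)C(=O)c1c(O)cc(O)cc1O | intermediate
6 | 3-chloro-3-methylbut-1-yne | CC(C)(Cl)C#C | starting material
7 | 4-[2,6-dihydroxy-4-(2-methylbut-3-yn-2-yloxy)benzoyl]phenyl pivalate | CC(C)(C)C(=O)Oc1ccc(cc1)C(=O)c1c(O)cc(OC(C)(C)C#C)cc1O | intermediate
8 | 4-[2-hydroxy-6-methoxy-4-(2-methylbut-3-yn-2-yloxy)benzoyl]phenyl pivalate | COc1cc(OC(C)(C)C#C)cc(O)c1C(=O)c1ccc(OC(=O)C(C)(C)C)cc1 | intermediate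
9 | 2-methylbut-3-en-2-ol | CC(C)(O)C=C | starting material
10 | tert-butyl 2-methylbut-3-en-2-yl carbonate | CC(C)(C)OC(=O)OC(C)(C)C=C | intermediate
11 | 4-[2-methoxy-4-(2-methylbut-3-yn-2-yloxy)-6-(2-methylbut-3-en-2-yloxy)benzoyl]phenyl pivalate | COc1cc(OC(C)(C)C#C)cc(OC(C)(C)C=C)c1C(=O)c1ccc(OC(=O)C(C)(C)C)cc1 | intermediate
12 | 4-[2-hydroxy-6-methoxy-3-(3-methylbut-2-en-1-yl)-4-(2-methylbut-3-yn-2-yloxy)benzoyl]phenyl pivalate (C8-prenylphenol propargyl ether; not isolated, step 8) | COc1cc(OC(C)(C)C#C)c(CC=C(C)C)c(O)c1C(=O)c1ccc(OC(=O)C(C)(C)C)cc1 | intermediate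
13 | 4-[2,4-dihydroxy-6-methoxy-5-(3-methylbuta-1,2-dien-1-yl)-3-(3-methylbut-2-en-1-yl)benzoyl]phenyl pivalate (ortho-allenylphenol; not isolated, step 8) | COc1c(C=C=C(C)C)c(O)c(CC=C(C)C)c(O)c1C(=O)c1ccc(OC(=O)C(C)(C)C)cc1 | intermediate
14 | 4-{[2-hydroxy-6-methoxy-5-[(Z)-3-methylbut-2-en-1-ylidene]-3-(3-methylbut-2-en-1-yl)-4-oxocyclohexa-1(6),2-dien-1-yl]carbonyl}phenyl pivalate (ortho-quinone methide; not isolated, step 8) | COC1=C(C(=O)c2ccc(OC(=O)C(C)(C)C)cc2)C(O)=C(CC=C(C)C)C(=O)/C1=C\C=C(C)C | intermediate
15 | vismiaphenone F 4'-O-pivalate: 4-[7-hydroxy-5-methoxy-2,2-dimethyl-8-(3-methylbut-2-en-1-yl)-2H-chromene-6-carbonyl]phenyl pivalate | COc1c2c(c(CC=C(C)C)c(O)c1C(=O)c1ccc(OC(=O)C(C)(C)C)cc1)OC(C)(C)C=C2 | intermediate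
16 | vismiaphenone F: (4-hydroxyphenyl)[7-hydroxy-5-methoxy-2,2-dimethyl-8-(3-methylbut-2-en-1-yl)-2H-chromen-6-yl]methanone | COc1c2c(c(CC=C(C)C)c(O)c1C(=O)c1ccc(O)cc1)OC(C)(C)C=C2 | target

**Count**
Total steps: 9. Longest linear sequence: 8 (steps 1–5 and 7–9; step 6 is a one-step side branch).

**Steps most likely to fail**

Step 8 (key step). The propargyl ether may begin its sigmatropic shift onto C8 before the allyl ether has fully migrated, or the tertiary allyl group may be lost by fragmentation before it rearranges. The fallback sets out from 11 and returns at 15, running the two events as separate operations with different activation. Eu(fod)3 (fod = 6,6,7,7,8,8,8-heptafluoro-2,2-dimethyloctane-3,5-dionate) in CHCl3 at about 50 °C should catalyse the allyl ether Claisen shift by chelation between the ether oxygen and the ketone, at a temperature where the propargyl ether is inert, so that 12 can be isolated. Compound 12 is then closed to 15 at room temperature by Ph3PAuNTf2-catalysed 6-endo hydroarylation of the propargyl ether in CH2Cl2, where monovalent gold activates the alkyne for attack by C4a, the only free ortho carbon. No compound outside the list is made.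

Step 7. Capture of the π-allyl complex by the hydrogen-bonded, flanked phenoxide may be slow, so that re-ionisation of the tertiary ether and drift to the linear prenyl ether, or C-allylation, take over. The fallback avoids π-allyl chemistry by the classical propargyl ether and semi-hydrogenation sequence, with the para oxygen masked meanwhile; it sets out from 5 and returns at 11. Silylation of 5 with TIPSCl and imidazole in DMF at 0 °C should take the unhindered para hydroxyl and give 4-[2,6-dihydroxy-4-(triisopropylsilyloxy)benzoyl]phenyl pivalate F1. Methylation with MeI and K2CO3 in acetone gives 4-[2-hydroxy-6-methoxy-4-(triisopropylsilyloxy)benzoyl]phenyl pivalate F2. Copper-catalysed etherification of the remaining hydroxyl with 6 (DBU, CuCl2·2H2O, dry MeCN) gives 4-[2-methoxy-6-(2-methylbut-3-yn-2-yloxy)-4-(triisopropylsilyloxy)benzoyl]phenyl pivalate F3. Lindlar-type semi-hydrogenation (H2, Pd/CaCO3 poisoned with Pb(OAc)2, quinoline, EtOAc) reduces its only alkyne to 4-[2-methoxy-6-(2-methylbut-3-en-2-yloxy)-4-(triisopropylsilyloxy)benzoyl]phenyl pivalate F4. Desilylation with TBAF buffered with AcOH in THF at 0 °C frees 4-[4-hydroxy-2-methoxy-6-(2-methylbut-3-en-2-yloxy)benzoyl]phenyl pivalate F5. Propargylation of its para hydroxyl with 6 under the conditions of step 4 gives 11.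

Step 4. Over-alkylation at an ortho hydroxyl or C-alkylation of the electron-rich ring may compete with clean mono-etherification at the para oxygen. The fallback differentiates the oxygens by the robust two-fold protection of acylphloroglucinols; it sets out from 5 and returns at 8. MOMCl (2.2 equiv) and i-Pr2NEt in CH2Cl2 at 0 °C should cap the para and one ortho hydroxyl to give 4-[2-hydroxy-4,6-bis(methoxymethoxy)benzoyl]phenyl pivalate F6. MeI and K2CO3 in refluxing acetone methylate the hydrogen-bonded hydroxyl to give 4-[2-methoxy-4,6-bis(methoxymethoxy)benzoyl]phenyl pivalate F7. HCl in MeOH at 40 °C removes both acetals to give 4-(2,4-dihydroxy-6-methoxybenzoyl)phenyl pivalate F8. Its para hydroxyl, now the only one not hydrogen-bonded, is propargylated with 6 (DBU, CuCl2·2H2O, MeCN, 0 °C) to give 8.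

**Further compounds**

F0 | step 8 | none | none
F1 | step 7 | 4-[2,6-dihydroxy-4-(triisopropylsilyloxy)benzoyl]phenyl pivalate | CC(C)(C)C(=O)Oc1ccc(cc1)C(=O)c1c(O)cc(O[Si](C(C)C)(C(C)C)C(C)C)cc1O
F2 | step 7 | 4-[2-hydroxy-6-methoxy-4-(triisopropylsilyloxy)benzoyl]phenyl pivalate | COc1cc(O[Si](C(C)C)(C(C)C)C(C)C)cc(O)c1C(=O)c1ccc(OC(=O)C(C)(C)C)cc1
F3 | step 7 | 4-[2-methoxy-6-(2-methylbut-3-yn-2-yloxy)-4-(triisopropylsilyloxy)benzoyl]phenyl pivalate | COc1cc(O[Si](C(C)C)(C(C)C)C(C)C)cc(OC(C)(C)C#C)c1C(=O)c1ccc(OC(=O)C(C)(C)C)cc1
F4 | step 7 | 4-[2-methoxy-6-(2-methylbut-3-en-2-yloxy)-4-(triisopropylsilyloxy)benzoyl]phenyl pivalate | COc1cc(O[Si](C(C)C)(C(C)C)C(C)C)cc(OC(C)(C)C=C)c1C(=O)c1ccc(OC(=O)C(C)(C)C)cc1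
F5 | step 7 | 4-[4-hydroxy-2-methoxy-6-(2-methylbut-3-en-2-yloxy)benzoyl]phenyl pivalate | COc1cc(O)cc(OC(C)(C)C=C)c1C(=O)c1ccc(OC(=O)C(C)(C)C)cc1
F6 | step 4 | 4-[2-hydroxy-4,6-bis(methoxymethoxy)benzoyl]phenyl pivalate | COCOc1cc(O)c(C(=O)c2ccc(OC(=O)C(C)(C)C)cc2)c(OCOC)c1
F7 | step 4 | 4-[2-methoxy-4,6-bis(methoxymethoxy)benzoyl]phenyl pivalate | COCOc1cc(OC)c(C(=O)c2ccc(OC(=O)C(C)(C)C)cc2)c(OCOC)c1
F8 | step 4 | 4-(2,4-dihydroxy-6-methoxybenzoyl)phenyl pivalate | COc1cc(O)cc(O)c1C(=O)c1ccc(OC(=O)C(C)(C)C)cc1
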